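**Retrosynthetic overview**

1. The last bond made is C2′–C3′ of the triene, by Stille coupling of an (E)-vinylstannane on the finished epoxyquinol core with an (E,E)-5-iodopentadienamide of 2-amino-3-hydroxycyclopent-2-enone.
2. The vinylstannane comes from a terminal alkyne (hydrostannation), and the enamide C–N bond from an α-iodo epoxy-enone plus (2E,4R)-2,4-dimethyloct-2-enamide (copper-catalysed amidation).
3. The epoxy-enone comes from an achiral 4-silyloxy-4-alkynylcyclohexa-2,5-dienone by an organocatalytic desymmetrising epoxidation that sets all three ring stereocentres; the dienone comes from p-benzoquinone monoketal and lithium (trimethylsilyl)acetylide.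
4. The side-chain amide comes from (R)-3-methylhept-1-ene (ozonolysis/Wittig, aminolysis), itself from a copper-catalysed asymmetric allylic methylation; the iododienamide comes from Takai olefination of ethyl (E)-4-oxobut-2-enoate and nitrosation/hydrogenation of cyclopentane-1,3-dione.
5. Ring order: both carbocycles are bought; the oxirane is the only ring formed (desymmetrisation step), and no ring is made or broken afterwards.

Assumption: (E)-1-bromohept-2-ene and lithium (trimethylsilyl)acetylide (0.5 M in THF) are taken as catalogue items, and for each chiral catalyst the enantiomer (or pseudo-enantiomer) named is the one expected by analogy with simple substrates, its mirror form being equally available if the first run shows the opposite sense.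

**Route**

Step 1
Reactants: 1 (E)-1-bromohept-2-ene
Product: 2 (R)-3-methylhept-1-ene
Conditions: MeMgBr (1.2 equiv), CuBr·SMe2 (1 mol%), (R,R)-Taniaphos (1.2 mol%), CH2Cl2, −75 °C; dried CH2Cl2 solution of 2 carried forward
Reagents that add atoms: methylmagnesium bromide, C[Mg]Br
Why: Copper-catalysed asymmetric allylic alkylation (anti SN2′) delivers the methyl group to one enantioface of C3 of the E-allyl bromide inside the chiral diphosphine pocket, giving the branched alkene and setting the (R) stereocentre.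

Step 2
Reactants: 2 (R)-3-methylhept-1-ene; 3 ethyl 2-(triphenyl-λ5-phosphanylidene)propanoate
Product: 6 ethyl (2E,4R)-2,4-dimethyloct-2-enoate, via ozonide 4 (not isolated), via (R)-2-methylhexanal 5 (not isolated)
Conditions: O3, CH2Cl2, −78 °C; PPh3 (1.1 equiv), −78 → 0 °C; then 3 (2.2 equiv, excess also consumes the formaldehyde), rt, 16 h
Reagents that add atoms: none
Why: Ozonolysis with reductive work-up unmasks the α-methyl aldehyde, which is trapped at once under neutral conditions by the stabilised ylide in an E-selective Wittig olefination, so the stereocentre set in step 1 is never exposed to base and is retained.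

Step 3
Reactants: 6 ethyl (2E,4R)-2,4-dimethyloct-2-enoate
Product: 7 (2E,4R)-2,4-dimethyloct-2-enamide
Conditions: AlMe3 (3 equiv), NH4Cl (3 equiv), toluene, 0 °C → rt; then 6, 50 °C, 16 h; 1 M HCl work-up; recrystallise (hexane) to raise ee
Reagents that add atoms: ammonium chloride, [NH4+].[Cl-]
Why: Aluminium-amide aminolysis of the ester gives the primary amide in one step without conjugate addition and without touching the allylic stereocentre.

Step 4
Reactants: 8 cyclopentane-1,3-dione
Product: 9 2-(hydroxyimino)cyclopentane-1,3-dione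
Conditions: NaNO2 (1.05 equiv), 2 M aq HCl, 0 °C, 1 h; filter
Reagents that add atoms: sodium nitrite, [Na+].[O-]N=O
Why: Electrophilic C-nitrosation of the fully enolised 1,3-dione at C2 by nitrous acid followed by tautomerisation gives the oxime.

Step 5
Reactants: 9 2-(hydroxyimino)cyclopentane-1,3-dione
Product: 10 2-amino-3-hydroxycyclopent-2-en-1-one hydrochloride
Conditions: H2 (1 atm), 10% Pd/C, HCl (1.2 equiv), MeOH, rt
Reagents that add atoms: hydrogen chloride, Cl
Why: Catalytic hydrogenation reduces the oxime to the amine while the vinylogous-acid carbonyls are untouched, and isolation as the hydrochloride prevents self-condensation.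

Step 6
Reactants: 11 ethyl (E)-4-oxobut-2-enoate
Product: 12 ethyl (2E,4E)-5-iodopenta-2,4-dienoate
Conditions: CHI3 (2 equiv), CrCl2 (6 equiv), THF, 0 °C, dark
Reagents that add atoms: iodoform, IC(I)I
Why: Takai olefination, in which the geminal dichromium species adds only to the aldehyde and collapses to the (E)-alkenyl iodide, leaving the existing (E)-enoate intact.

Step 7
Reactants: 12 ethyl (2E,4E)-5-iodopenta-2,4-dienoate
Product: 13 (2E,4E)-5-iodopenta-2,4-dienoic acid
Conditions: LiOH·H2O (2 equiv), THF/H2O 3:1, 0 °C → rt; 1 M HCl to pH 2; recrystallise (removes traces of the 4Z isomer)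
Reagents that add atoms: lithium hydroxide, [Li+].[OH-]
Why: Saponification by acyl–oxygen cleavage is fast at 0 °C, whereas the alkenyl iodide is inert to cold hydroxide.

Step 8
Reactants: 13 (2E,4E)-5-iodopenta-2,4-dienoic acid; 10 2-amino-3-hydroxycyclopent-2-en-1-one hydrochloride
Product: 15 (2E,4E)-N-(2-hydroxy-5-oxocyclopent-1-en-1-yl)-5-iodopenta-2,4-dienamide, via acid chloride 14 (not isolated)
Conditions: (COCl)2 (1.2 equiv), DMF (cat.), CH2Cl2, 0 °C → rt, evaporate; then 10 (1.1 equiv), Et3N (2.5 equiv), THF/DMF, 0 °C → rt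
Reagents that add atoms: none
Why: Acid chloride formation and N-acylation of the liberated amine give the amide, any O-acylated enol transferring its acyl group to nitrogen.

Step 9
Reactants: 16 4,4-dimethoxycyclohexa-2,5-dien-1-one; 17 lithium (trimethylsilyl)acetylide
Product: 20 4-(triethylsilyloxy)-4-[(trimethylsilyl)ethynyl]cyclohexa-2,5-dien-1-one, via lithium alkoxide 18 (not isolated), via silyl ether ketal 19 (not isolated)
Conditions: 17 (1.1 equiv, 0.5 M in THF), THF, −78 °C, 1 h; Et3SiOTf (1.3 equiv), 2,6-lutidine (1.5 equiv), −78 → 0 °C; then 5% aq oxalic acid, THF, 0 °C, 30 min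
Reagents that add atoms: triethylsilyl trifluoromethanesulfonate, CC[Si](CC)(CC)OS(=O)(=O)C(F)(F)F; water, O
Why: 1,2-Addition of the acetylide to the only free carbonyl of the quinone monoketal, in situ O-silylation of the tertiary alkoxide and mild acid hydrolysis of the very labile dienyl ketal give the achiral, mirror-symmetric dienone.

Step 10
Reactants: 20 4-(triethylsilyloxy)-4-[(trimethylsilyl)ethynyl]cyclohexa-2,5-dien-1-one
Product: 21 (1S,5S,6R)-5-(triethylsilyloxy)-5-[(trimethylsilyl)ethynyl]-7-oxabicyclo[4.1.0]hept-3-en-2-one (oxirane oxygen anti to the silyloxy group)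
Conditions: 9-amino-9-deoxy-epi-quinine (10 mol%), CF3CO2H (20 mol%), 50% aq H2O2 (1.2 equiv), 1,4-dioxane, 30 °C, 24–48 h, stopped at about 90% conversion
Reagents that add atoms: hydrogen peroxide, OO
Why: Proposed new method: an iminium-catalysed Weitz–Scheffer epoxidation is used to desymmetrise a prochiral 4,4-disubstituted cyclohexa-2,5-dienone, in that the cinchona primary amine condenses with the ketone to a cross-conjugated iminium whose protonated quinuclidine hydrogen-bonds H2O2 and delivers it to only one of the two enantiotopic β-carbons, attack is confined to the ring face anti to the bulky triethylsilyloxy group (the rod-like silylalkyne does not shield its face and the C–O bond lies antiperiplanar to the incoming nucleophile), and the β-hydroperoxy enamine closes onto the O–O bond to the cis-fused oxirane, so the three ring stereocentres are set together and the minor enantiomer is preferentially drained to the achiral bis-epoxide; the closest known reaction types are the cinchona-primary-amine salt-catalysed epoxidation of simple cyclic enones with aqueous H2O2 and the chiral phase-transfer epoxidation of quinone monoketals.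

Step 11
Reactants: 21 (1S,5S,6R)-5-(triethylsilyloxy)-5-[(trimethylsilyl)ethynyl]-7-oxabicyclo[4.1.0]hept-3-en-2-one
Product: 22 (1S,5S,6R)-3-iodo-5-(triethylsilyloxy)-5-[(trimethylsilyl)ethynyl]-7-oxabicyclo[4.1.0]hept-3-en-2-one
Conditions: I2 (2 equiv), pyridine/CH2Cl2 1:1, 0 °C → rt, dark; aq Na2S2O3
Reagents that add atoms: iodine, II
Why: Amine-mediated α-iodination of the enone (conjugate addition of pyridine, iodination of the enolate, elimination) functionalises only the enone α-carbon, and neither the oxirane nor the silylalkyne reacts with I2/pyridine.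

Step 12
Reactants: 22 (1S,5S,6R)-3-iodo-5-(triethylsilyloxy)-5-[(trimethylsilyl)ethynyl]-7-oxabicyclo[4.1.0]hept-3-en-2-one; 7 (2E,4R)-2,4-dimethyloct-2-enamide
Product: 23 (2E,4R)-2,4-dimethyl-N-{(1S,5S,6R)-2-oxo-5-(triethylsilyloxy)-5-[(trimethylsilyl)ethynyl]-7-oxabicyclo[4.1.0]hept-3-en-3-yl}oct-2-enamide
Conditions: CuI (20 mol%), N,N′-dimethylethylenediamine (40 mol%), Cs2CO3 (1.5 equiv), 7 (1.2 equiv), toluene, 55 °C, Ar
Reagents that add atoms: none
Why: Copper-catalysed vinylic C–N coupling (Goldberg-type amidation) of the activated α-iodoenone with the primary amide forms the enamide under mild carbonate conditions, the silyl groups masking both the alkyne C–H and the tertiary alkoxide so that no stereocentre is touched.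

Step 13
Reactants: 23 (2E,4R)-2,4-dimethyl-N-{(1S,5S,6R)-2-oxo-5-(triethylsilyloxy)-5-[(trimethylsilyl)ethynyl]-7-oxabicyclo[4.1.0]hept-3-en-3-yl}oct-2-enamide
Product: 24 (2E,4R)-N-[(1S,5S,6R)-5-ethynyl-5-hydroxy-2-oxo-7-oxabicyclo[4.1.0]hept-3-en-3-yl]-2,4-dimethyloct-2-enamide
Conditions: Bu4NF (2.5 equiv), AcOH (2.7 equiv), THF, 0 °C → rt
Reagents that add atoms: none
Why: Fluoride cleaves both the O–Si and the alkynyl C–Si bonds, and the acetic acid buffer keeps the tertiary alkoxide protonated so that the anti-disposed epoxy alcohol cannot undergo Payne rearrangement.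

Step 14
Reactants: 24 (2E,4R)-N-[(1S,5S,6R)-5-ethynyl-5-hydroxy-2-oxo-7-oxabicyclo[4.1.0]hept-3-en-3-yl]-2,4-dimethyloct-2-enamide
Product: 25 (2E,4R)-N-{(1S,5S,6R)-5-hydroxy-2-oxo-5-[(E)-2-(tributylstannyl)ethenyl]-7-oxabicyclo[4.1.0]hept-3-en-3-yl}-2,4-dimethyloct-2-enamide
Conditions: Bu3SnH (1.2 equiv, slow addition), PdCl2(PPh3)2 (3 mol%), THF, 0 °C, 30 min; Et3N-deactivated silica
Reagents that add atoms: tributyltin hydride, CCCC[SnH](CCCC)CCCC
Why: Palladium-catalysed hydrostannation is a syn addition that places tin on the terminal carbon because the internal carbon is shielded by the quaternary carbinol centre, giving the (E)-alkenylstannane faster than any conjugate reduction of the enone.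

Step 15
Reactants: 25 (2E,4R)-N-{(1S,5S,6R)-5-hydroxy-2-oxo-5-[(E)-2-(tributylstannyl)ethenyl]-7-oxabicyclo[4.1.0]hept-3-en-3-yl}-2,4-dimethyloct-2-enamide; 15 (2E,4E)-N-(2-hydroxy-5-oxocyclopent-1-en-1-yl)-5-iodopenta-2,4-dienamide
Product: 26 (2E,4R)-N-[(1S,5R,6R)-5-hydroxy-5-[(1E,3E,5E)-7-[(2-hydroxy-5-oxocyclopent-1-en-1-yl)amino]-7-oxohepta-1,3,5-trien-1-yl]-2-oxo-7-oxabicyclo[4.1.0]hept-3-en-3-yl]-2,4-dimethyloct-2-enamide (target; the C5 descriptor changes from S to R only through the change in substituent priorities)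
Conditions: PdCl2(MeCN)2 (5 mol%), 15 (1.1 equiv), DMF, rt, dark, Ar
Reagents that add atoms: none
Why: Stille cross-coupling of the alkenyl iodide with the alkenylstannane proceeds with retention at both sp2 carbons under ligand-free, base-free conditions that tolerate the epoxide, the free tertiary alcohol and the acidic enol, completing the all-E triene without touching any stereocentre.

**Compound list**

1 | (E)-1-bromohept-2-ene | CCCC/C=C/CBr | starting material
2 | (R)-3-methylhept-1-ene | CCCC[C@@H](C)C=C | intermediate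
3 | ethyl 2-(triphenyl-λ5-phosphanylidene)propanoate | CCOC(=O)C(C)=P(c1ccccc1)(c1ccccc1)c1ccccc1 | starting material
4 | 3-[(2R)-hexan-2-yl]-1,2,4-trioxolane (ozonide, mixture at the ring carbon) | CCCC[C@@H](C)C1OCOO1 | intermediate
5 | (R)-2-methylhexanal | CCCC[C@@H](C)C=O | intermediate
6 | ethyl (2E,4R)-2,4-dimethyloct-2-enoate | CCCC[C@@H](C)/C=C(\C)C(=O)OCC | intermediate
7 | (2E,4R)-2,4-dimethyloct-2-enamide | CCCC[C@@H](C)/C=C(\C)C(N)=O | intermediate
8 | cyclopentane-1,3-dione | O=C1CCC(=O)C1 | starting material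
9 | 2-(hydroxyimino)cyclopentane-1,3-dione | ON=C1C(=O)CCC1=O | intermediate
10 | 2-amino-3-hydroxycyclopent-2-en-1-one hydrochloride | NC1=C(O)CCC1=O.Cl | intermediate
11 | ethyl (E)-4-oxobut-2-enoate | CCOC(=O)/C=C/C=O | starting material
12 | ethyl (2E,4E)-5-iodopenta-2,4-dienoate | CCOC(=O)/C=C/C=C/I | intermediate
13 | (2E,4E)-5-iodopenta-2,4-dienoic acid | OC(=O)/C=C/C=C/I | intermediate
14 | (2E,4E)-5-iodopenta-2,4-dienoyl chloride (acid chloride) | ClC(=O)/C=C/C=C/I | intermediate
15 | (2E,4E)-N-(2-hydroxy-5-oxocyclopent-1-en-1-yl)-5-iodopenta-2,4-dienamide | I/C=C/C=C/C(=O)NC1=C(O)CCC1=O | intermediate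
16 | 4,4-dimethoxycyclohexa-2,5-dien-1-one | COC1(OC)C=CC(=O)C=C1 | starting material
17 | lithium (trimethylsilyl)acetylide | [Li+].[C-]#C[Si](C)(C)C | starting material
18 | lithium 4,4-dimethoxy-1-[(trimethylsilyl)ethynyl]cyclohexa-2,5-dien-1-olate (lithium alkoxide) | [Li+].[O-]C1(C#C[Si](C)(C)C)C=CC(OC)(OC)C=C1 | intermediate
19 | triethyl({4,4-dimethoxy-1-[(trimethylsilyl)ethynyl]cyclohexa-2,5-dien-1-yl}oxy)silane (silyl ether ketal) | COC1(OC)C=CC(O[Si](CC)(CC)CC)(C#C[Si](C)(C)C)C=C1 | intermediate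
20 | 4-(triethylsilyloxy)-4-[(trimethylsilyl)ethynyl]cyclohexa-2,5-dien-1-one | O=C1C=CC(O[Si](CC)(CC)CC)(C#C[Si](C)(C)C)C=C1 | intermediate
21 | (1S,5S,6R)-5-(triethylsilyloxy)-5-[(trimethylsilyl)ethynyl]-7-oxabicyclo[4.1.0]hept-3-en-2-one | C1=C[C@](O[Si](CC)(CC)CC)(C#C[Si](C)(C)C)[C@@H]2O[C@@H]2C1=O | intermediate
22 | (1S,5S,6R)-3-iodo-5-(triethylsilyloxy)-5-[(trimethylsilyl)ethynyl]-7-oxabicyclo[4.1.0]hept-3-en-2-one | IC1=C[C@](O[Si](CC)(CC)CC)(C#C[Si](C)(C)C)[C@@H]2O[C@@H]2C1=O | intermediate
23 | (2E,4R)-2,4-dimethyl-N-{(1S,5S,6R)-2-oxo-5-(triethylsilyloxy)-5-[(trimethylsilyl)ethynyl]-7-oxabicyclo[4.1.0]hept-3-en-3-yl}oct-2-enamide | CCCC[C@@H](C)/C=C(\C)C(=O)NC1=C[C@](O[Si](CC)(CC)CC)(C#C[Si](C)(C)C)[C@@H]2O[C@@H]2C1=O | intermediate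
24 | (2E,4R)-N-[(1S,5S,6R)-5-ethynyl-5-hydroxy-2-oxo-7-oxabicyclo[4.1.0]hept-3-en-3-yl]-2,4-dimethyloct-2-enamide | CCCC[C@@H](C)/C=C(\C)C(=O)NC1=C[C@](O)(C#C)[C@@H]2O[C@@H]2C1=O | intermediate
25 | (2E,4R)-N-{(1S,5S,6R)-5-hydroxy-2-oxo-5-[(E)-2-(tributylstannyl)ethenyl]-7-oxabicyclo[4.1.0]hept-3-en-3-yl}-2,4-dimethyloct-2-enamide | CCCC[C@@H](C)/C=C(\C)C(=O)NC1=C[C@](O)(/C=C/[Sn](CCCC)(CCCC)CCCC)[C@@H]2O[C@@H]2C1=O | intermediate
26 | (2E,4R)-N-[(1S,5R,6R)-5-hydroxy-5-[(1E,3E,5E)-7-[(2-hydroxy-5-oxocyclopent-1-en-1-yl)amino]-7-oxohepta-1,3,5-trien-1-yl]-2-oxo-7-oxabicyclo[4.1.0]hept-3-en-3-yl]-2,4-dimethyloct-2-enamide | CCCC[C@@H](C)/C=C(\C)C(=O)NC1=C[C@](O)(/C=C/C=C/C=C/C(=O)NC2=C(O)CCC2=O)[C@@H]2O[C@@H]2C1=O | target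

**Step count and risks**

Total step count: 15. Longest linear sequence: 7 steps (steps 9–15 from 16; the branch through steps 1–3 and 12–15 is equally long).

The three steps most likely to fail:

Step 10 (the proposed new desymmetrising epoxidation). Iminium formation on the cross-conjugated ketone may be slow, the enantiotopic-alkene selectivity or the anti selectivity may be insufficient, and over-oxidation to the bis-epoxide may erode the yield. The fallback uses known chemistry and sets out from 20: a substrate-controlled Weitz–Scheffer epoxidation with t-BuOOH and DBU in CH2Cl2 at 0 °C, in which the peroxide anion attacks anti to the silyloxy group, gives the racemic anti-epoxide. This is 21 together with its mirror image (1R,5R,6S)-5-(triethylsilyloxy)-5-[(trimethylsilyl)ethynyl]-7-oxabicyclo[4.1.0]hept-3-en-2-one F1, which is removed by preparative HPLC on an amylose tris(3,5-dimethylphenylcarbamate) phase; the route is rejoined at 21.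

Step 12 (copper-catalysed amidation). The α-iodoenone is hindered and base-sensitive, and the conjugated primary amide is a modest nucleophile. The fallback sets out from 22 and brings the nitrogen in first: coupling with tert-butyl carbamate under Pd2(dba)3/Xantphos/Cs2CO3 in dioxane at 60 °C gives tert-butyl N-{(1S,5S,6R)-2-oxo-5-(triethylsilyloxy)-5-[(trimethylsilyl)ethynyl]-7-oxabicyclo[4.1.0]hept-3-en-3-yl}carbamate F2. Me3SiOTf/2,6-lutidine followed by MeOH then frees (1S,5S,6R)-3-amino-5-(triethylsilyloxy)-5-[(trimethylsilyl)ethynyl]-7-oxabicyclo[4.1.0]hept-3-en-2-one F3. In parallel, ester 6 is saponified with LiOH to (2E,4R)-2,4-dimethyloct-2-enoic acid F4 and converted with (COCl)2 into (2E,4R)-2,4-dimethyloct-2-enoyl chloride F5. Acylation of F3 with F5 (pyridine, CH2Cl2, 0 °C) gives 23, where the route is rejoined.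

Step 14 (hydrostannation). Tin hydride and zerovalent palladium may reduce the enone or the epoxy ketone, or give some of the internal stannane. The fallback sets out from 24 and avoids tin: Sonogashira coupling with 15 (PdCl2(PPh3)2, CuI, Et3N, THF, rt) gives the dienyne (2E,4R)-N-[(1S,5S,6R)-5-hydroxy-5-[(3E,5E)-7-[(2-hydroxy-5-oxocyclopent-1-en-1-yl)amino]-7-oxohepta-3,5-dien-1-yn-1-yl]-2-oxo-7-oxabicyclo[4.1.0]hept-3-en-3-yl]-2,4-dimethyloct-2-enamide F6. Trans-hydrosilylation with (EtO)3SiH and [Cp*Ru(MeCN)3]PF6 in CH2Cl2 gives the alkenylsilane (2E,4R)-N-[(1S,5S,6R)-5-hydroxy-5-[(1Z,3E,5E)-7-[(2-hydroxy-5-oxocyclopent-1-en-1-yl)amino]-7-oxo-2-(triethoxysilyl)hepta-1,3,5-trien-1-yl]-2-oxo-7-oxabicyclo[4.1.0]hept-3-en-3-yl]-2,4-dimethyloct-2-enamide F7. Protodesilylation with AgF in THF/MeOH/H2O then gives the E-alkene, so this fallback replaces steps 14 and 15 and comes back to the route at the target 26.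

**Further compounds**

F1 | step 10 | (1R,5R,6S)-5-(triethylsilyloxy)-5-[(trimethylsilyl)ethynyl]-7-oxabicyclo[4.1.0]hept-3-en-2-one | C1=C[C@@](O[Si](CC)(CC)CC)(C#C[Si](C)(C)C)[C@H]2O[C@H]2C1=O
F2 | step 12 | tert-butyl N-{(1S,5S,6R)-2-oxo-5-(triethylsilyloxy)-5-[(trimethylsilyl)ethynyl]-7-oxabicyclo[4.1.0]hept-3-en-3-yl}carbamate | CC(C)(C)OC(=O)NC1=C[C@](O[Si](CC)(CC)CC)(C#C[Si](C)(C)C)[C@@H]2O[C@@H]2C1=O
F3 | step 12 | (1S,5S,6R)-3-amino-5-(triethylsilyloxy)-5-[(trimethylsilyl)ethynyl]-7-oxabicyclo[4.1.0]hept-3-en-2-one | NC1=C[C@](O[Si](CC)(CC)CC)(C#C[Si](C)(C)C)[C@@H]2O[C@@H]2C1=O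
F4 | step 12 | (2E,4R)-2,4-dimethyloct-2-enoic acid | CCCC[C@@H](C)/C=C(\C)C(=O)O
F5 | step 12 | (2E,4R)-2,4-dimethyloct-2-enoyl chloride | CCCC[C@@H](C)/C=C(\C)C(=O)Cl
F6 | step 14 | (2E,4R)-N-[(1S,5S,6R)-5-hydroxy-5-[(3E,5E)-7-[(2-hydroxy-5-oxocyclopent-1-en-1-yl)amino]-7-oxohepta-3,5-dien-1-yn-1-yl]-2-oxo-7-oxabicyclo[4.1.0]hept-3-en-3-yl]-2,4-dimethyloct-2-enamide | CCCC[C@@H](C)/C=C(\C)C(=O)NC1=C[C@](O)(C#C/C=C/C=C/C(=O)NC2=C(O)CCC2=O)[C@@H]2O[C@@H]2C1=O
F7 | step 14 | (2E,4R)-N-[(1S,5S,6R)-5-hydroxy-5-[(1Z,3E,5E)-7-[(2-hydroxy-5-oxocyclopent-1-en-1-yl)amino]-7-oxo-2-(triethoxysilyl)hepta-1,3,5-trien-1-yl]-2-oxo-7-oxabicyclo[4.1.0]hept-3-en-3-yl]-2,4-dimethyloct-2-enamide | CCCC[C@@H](C)/C=C(\C)C(=O)NC1=C[C@](O)(/C=C(/C=C/C=C/C(=O)NC2=C(O)CCC2=O)[Si](OCC)(OCC)OCC)[C@@H]2O[C@@H]2C1=O
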